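**Remarks (assumptions on the chemistry)**

- Numbering is that of the germacrane skeleton: C1 ketone, C2=C3 furanone alkene, C4(=C5) carrying methyl C15, C6 (lactone oxygen), C7, C8 (ester oxygen), C9, C10 (quaternary, methyl C14, ether oxygen to C3), C11=C13 exocyclic methylene, C12 lactone carbonyl. Ring A is the 3(2H)-furanone, ring B the ten-membered carbocycle, ring C the lactone.
- The target is (4Z,6S,7S,8R,10R). Under a suprafacial methyl shift the (R) carbinol of 10 maps onto (R)-C10 of 11 and 29, and the Z enyne of 1 maps onto the 4Z alkene, so the stereochemical bookkeeping needs no correction.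
- The sense of induction in the two catalytic alkynylations (steps 2 and 10) is assigned by analogy. The ligand antipode that delivers the stated configuration is used (both antipodes are available), and the configuration should be confirmed (MTPA ester) before continuing.
- The C6 oxygen is carried through the key step as a tert-butyldiphenylsilyl ether: it is bulkier and less Lewis basic than a smaller silyl ether, so it should neither attack the gold-activated alkyne nor be lost to traces of HCl from AuCl3. The C8 oxygen is a PMB ether so that it can be removed late under neutral oxidative conditions.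

## Structural features

The target is a furanoheliangolide: a ten-membered carbocycle (ring B, C1–C10) bridged by an oxygen from C3 to C10, so that O, C3, C2, C1 and C10 form a 3(2H)-furanone (ring A). An α-methylene-γ-butyrolactone (ring C) is trans-fused across C6–C7. The trisubstituted C4=C5 alkene is Z (ring-cis) and conjugated with the furanone enone, so C1–C6 form one rigid, nearly planar cross-conjugated unit. C6, C7 and C8 are contiguous stereocentres (H6/H7 trans, O8 anti to C6 across C7–C8). The quaternary ether carbon C10 is separated from this triad by the C9 methylene. The fragile parts are the exocyclic methylene lactone, the (E)-2-(acetoxymethyl)but-2-enoate (Michael acceptor and allylic acetate), and the Z dienone, which can isomerise. Any C8 carbonyl intermediate has the furanone oxygen on its β-carbon and can lose it by E1cB, and C6–H becomes acidic whenever C7=C11 is endocyclic. The real difficulty is twofold: closing the strained oxa-bridged medium ring (nine atoms through the ether oxygen) with control of the triad relative to remote C10, and making the quaternary centre C10 as one enantiomer. The key step exploits the fact that in ring A the quaternary, oxygen-bearing C10 sits directly next to the C1 ketone with the C2=C3 enol ether opposite. This is the pattern left by cycloisomerisation of a 2-hydroxy-2-alkynyl ketone in which the carbinol carbon becomes C1 and the ketone carbon becomes C10 after a 1,2-methyl shift.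

## Logic of the disconnections

**29 ⇒ 22 + 28.** The C8–O acyl bond is cut. The side chain carries an allylic acetate and an enoate that would not survive organometallic steps, so it is added last. This separates a seven-carbon acid from the tricyclic alcohol. The forward acylation must reach a hindered secondary alcohol without harming the methylene lactone or scrambling the side-chain alkene.

**28 ⇒ 27 ⇒ 25 ⇒ 23 + 24.** The tert-butyl ester C–O bond, the primary allylic C–O bond (transposed from the secondary position of 26) and the Cα–C(carbinol) bond are cut in turn. This reduces 28 to two commodity chemicals. The forward transposition must end at the E alkene, and the acid must be released without touching the acetate.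

**22 ⇒ 21.** The ring bond C7–C8 is cut. Its formation creates C7 and C8 and regenerates C11=C13 from a lactone already at the right oxidation level. This opens rings B and C of 22 into a furanone and a butenolide joined by the Z alkene. The forward step must close a nine-membered ring under neutral conditions (the C8 aldehyde has the C10 oxygen in the β position), add anti to the C5 substituent at C7, and select one face of the aldehyde.

**21 ⇒ 20 ⇒ 19.** The C8 aldehyde is traced to the alcohol and then to the PMB ether. The aldehyde is the most base-labile intermediate and is therefore unveiled immediately before ring closure. Deprotection and oxidation must be neutral and must spare the allylic bromide.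

**19 ⇒ 18 ⇒ 17.** The C13–Br bond and then the C11–C13 bond are cut, so C13 comes from formaldehyde. This leaves the unsubstituted butenolide in 17. The nucleophile-catalysed hydroxymethylation must not deprotonate C6–H.

**17 ⇒ 15 (through 16) ⇒ 13 + 14.** The lactone O6–C12 bond and the C6–C7 bond are cut. C7, C11 and C12 arrive as one alkynoate, and C6 is the single centre that must be set by a reagent because it is remote from C10. The forward addition must differentiate the faces of a Z enal without isomerising it, and the reduction must stop at the cis alkene.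

**13 ⇒ 12 ⇒ 11.** Only the oxidation level and the silyl group at C6 change. The silyl ether must come off in the presence of the PMB ether.

**11 ⇒ 10 (key step).** The O–C3 bond of ring A is cut and the C10–CH3 bond is returned to C1. This turns ring A and its quaternary ether centre into an acyclic tertiary propargylic alcohol, a centre that carbonyl alkynylation can deliver. The forward step must be a stereospecific suprafacial shift, with O-attack by the carbonyl only and retention of the Z alkene.

**10 ⇒ 6 + 9; 9 ⇒ 8 ⇒ 7.** The C8–C9 bond is cut. C8 and its protected oxygen are added as an alkoxymethyl electrophile at the only enolisable position of 6. The forward alkylation must occur on carbon in the presence of the tertiary alkoxide.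

**6 ⇒ 4 (through 5).** The C10–C9 bond is cut (C9 from a methyl Grignard reagent). The ester of 4 is the handle. Over-addition must be avoided.

**4 ⇒ 2 + 3; 2 ⇒ 1.** The C1–C2 bond is cut between a terminal alkyne and the ketone carbonyl of 3. This sets the only stereocentre of 10 and uses the Z geometry of 1 unchanged. The forward addition must be enantioselective at a small, enolisable keto ester.

## Other disconnections considered

**Alternative 1:** The cut is the C4=C5 double bond, traced to the eleven-membered cyclic sulfone A1 with sulfur between C4 and C5. In the forward step C2Cl6/KOt-Bu chlorinates an α-carbon of A1, 1,3-elimination gives an episulfone, SO2 is lost, and the ring contracts to A2 with the alkene in place (Ramberg–Bäcklund).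
- *In favour:* the ring is first closed as a larger thioether by C–S alkylation, and the bicyclic frame enforces the ring-cis alkene.
- *Against:* KOt-Bu meets several acidic sites in A1. The carbanion at C5 has the lactone oxygen on C6 in the β position (E1cB opening), and the lactone α-carbon C11 can be chlorinated instead. A2 also lacks C13, so α-methylenation, desilylation and acylation follow.
- *Comparison.* Structure: it makes the alkene and ring B in one operation, and the C6–C8 triad could be fixed on an open chain beforehand, which is better than the chosen plan, where C8 is left to the ring closure. Mechanism: it is the weaker plan, being anionic and strongly basic where the chosen ring closure is neutral. Step economy: roughly equal up to the ring and worse after it.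

**Alternative 2:** The cut is C1–C2. The open-chain aldehyde A3 carries the terminal Z enyne; LiN(SiMe3)2 forms the acetylide, which adds to the C1 aldehyde and closes the cyclodecenynol A4. Oxidation to the ynone, release of the C10 hydroxyl and transannular conjugate addition then give the furanone.
- *In favour:* the aldehyde has no α-hydrogen, and the carbinol configuration is irrelevant. All four stereocentres, C10 included, are set beforehand by ordinary reagent-controlled steps. This is better than the chosen plan, where C10 relies on a chirality transfer supported only by analogy and C8 on substrate control. Furanone closure by conjugate addition is the equal of the gold step in reliability.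
- *Against:* a ten-membered ring must accommodate a bent alkyne next to a Z alkene, and a chain with four protected oxygens must be cyclised. C12 is at the alcohol level in A4, so oxidation, three deprotections, oxidative lactonisation and acylation follow with five kinds of protecting group.
- *Comparison.* Structure: better stereochemical certainty. Mechanism: a simple polar addition, but with more strain in the ring-closing step. Step economy: about equal in length after the key step, with a heavier protecting-group load.

**Alternative 3:** The cut is C5–C6. A5 has the furanone, a Z alkenyl iodide at C5, the C6 aldehyde and the C12 methyl ester. CrCl2 with catalytic NiCl2 (zerovalent nickel inserts into C–I and the alkenyl group passes to trivalent chromium) adds C5 to the aldehyde, and the C6 alkoxide lactonises to A6.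
- *In favour:* A6 is two steps from 29 (desilylation gives 22, then acylation), which is better than the chosen plan after ring closure. The coupling retains alkene geometry and is neutral, the equal of the chosen CrCl2 closure.
- *Against:* the aldehyde of A5 sits on C7, a stereocentre that is both α to the formyl group and allylic to the acrylate, so epimerisation or migration of C11=C13 into conjugation threatens. C6 is formed under substrate control, the same kind of uncertainty as C8 in the chosen plan. A5 itself is laborious, and ring A must still be made earlier.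
- *Comparison.* Structure: this alternative competes with the endgame, not with the construction of ring A and C10. Mechanism: equal. Step economy: better after ring closure, probably worse before it.

Key step: step 7

---

**Step 1**
Reactants: 1 (2Z)-3-methylpent-2-en-4-yn-1-ol
Product: 2 tert-butyl{[(2Z)-3-methylpent-2-en-4-yn-1-yl]oxy}diphenylsilane
Conditions: t-BuPh2SiCl, imidazole, DMF, 0 → 23 °C
Reagents that add atoms: tert-butyl(chloro)diphenylsilane, CC(C)(C)[Si](Cl)(c1ccccc1)c1ccccc1
Why: Silyl ether formation on a primary alcohol; the Z enyne is a spectator. The bulky diphenylsilyl group is chosen for the later gold step.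

**Step 2**
Reactants: 2 tert-butyl{[(2Z)-3-methylpent-2-en-4-yn-1-yl]oxy}diphenylsilane; 3 ethyl pyruvate
Product: 4 ethyl (2R,5Z)-7-[(tert-butyldiphenylsilyl)oxy]-2-hydroxy-2,5-dimethylhept-5-en-3-ynoate
Conditions: Zn(OTf)2 (20 mol%), 2-(dimethylamino)-1-(4-nitrophenyl)-3-[(tert-butyldimethylsilyl)oxy]propan-1-ol (antipode giving 2R, 22 mol%), Et3N (30 mol%), toluene, 70 °C, slow addition of 3
Reagents that add atoms: none
Why: Catalytic enantioselective alkynylation of an α-keto ester: the zinc acetylide formed in situ adds to the ketone carbonyl, which is held with the ester on the zinc amino-alkoxide so that one face is shielded. This sets the tertiary carbinol (future C1) as R; the facial sense rests on analogy.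

**Step 3**
Reactants: 4 ethyl (2R,5Z)-7-[(tert-butyldiphenylsilyl)oxy]-2-hydroxy-2,5-dimethylhept-5-en-3-ynoate
Product: 6 (3R,6Z)-8-[(tert-butyldiphenylsilyl)oxy]-3-hydroxy-3,6-dimethyloct-6-en-4-yn-2-one, via Weinreb amide 5 (not isolated)
Conditions: MeNH(OMe)·HCl, i-PrMgCl, THF, −20 °C; then MeMgBr, −20 → 0 °C; aq. NH4Cl
Reagents that add atoms: N,O-dimethylhydroxylamine hydrochloride, CNOC.Cl (its atoms remain only in 5); methylmagnesium bromide, C[Mg]Br
Why: Weinreb amide formation from the ester with the chloromagnesium amide, then Grignard addition to the Weinreb amide; the chelated tetrahedral intermediate stops at the ketone. The carbinol is carried as its magnesium alkoxide and its configuration is untouched.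

**Step 4**
Reactants: 7 4-methoxybenzyl alcohol
Product: 8 1-methoxy-4-{[(methylsulfanyl)methoxy]methyl}benzene
Conditions: NaH, ClCH2SMe, NaI (cat.), THF, 0 → 23 °C
Reagents that add atoms: chloromethyl methyl sulfide, CSCCl
Why: Williamson etherification of the sodium alkoxide with an α-chloro sulfide gives the O,S-acetal.

**Step 5**
Reactants: 8 1-methoxy-4-{[(methylsulfanyl)methoxy]methyl}benzene
Product: 9 1-[(chloromethoxy)methyl]-4-methoxybenzene
Conditions: SO2Cl2, CH2Cl2, −78 °C; volatiles removed, used crude
Reagents that add atoms: sulfuryl chloride, O=S(=O)(Cl)Cl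
Why: Chlorinolysis of the O,S-acetal: S-chlorination, loss of the sulfenyl chloride and capture of the oxocarbenium ion by chloride. This avoids the HCl/formaldehyde route, which would cleave the PMB ether.

**Step 6**
Reactants: 6 (3R,6Z)-8-[(tert-butyldiphenylsilyl)oxy]-3-hydroxy-3,6-dimethyloct-6-en-4-yn-2-one; 9 1-[(chloromethoxy)methyl]-4-methoxybenzene
Product: 10 (4R,7Z)-9-[(tert-butyldiphenylsilyl)oxy]-4-hydroxy-1-[(4-methoxybenzyl)oxy]-4,7-dimethylnon-7-en-5-yn-3-one
Conditions: LiN(i-Pr)2 (2.2 equiv), THF, −78 °C; then 9 (1.2 equiv), −78 → −40 °C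
Reagents that add atoms: none
Why: Ketone enolate alkylation with an alkoxymethyl chloride through the alkoxide–enolate dianion; only the methyl group can be enolised. The enolate carbon should react faster than the hindered lithium tert-alkoxide, and the stereocentre is not involved.

**Step 7 (key step)**
Reactants: 10 (4R,7Z)-9-[(tert-butyldiphenylsilyl)oxy]-4-hydroxy-1-[(4-methoxybenzyl)oxy]-4,7-dimethylnon-7-en-5-yn-3-one
Product: 11 (2R)-5-{(2Z)-4-[(tert-butyldiphenylsilyl)oxy]but-2-en-2-yl}-2-{2-[(4-methoxybenzyl)oxy]ethyl}-2-methylfuran-3(2H)-one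
Conditions: AuCl3 (5 mol%), CH2Cl2, 23 °C
Reagents that add atoms: none
Why: AuCl3 (trivalent gold) coordinates the C2≡C3 alkyne and the C10 carbonyl oxygen attacks C3 anti to the metal, giving a cyclic oxocarbenium ion with a vinylgold at C2. The C1 carbinol then undergoes a semipinacol-type 1,2-shift: methyl moves suprafacially from C1 to cationic C10 while the hydroxyl becomes the C1 ketone, and protodeauration at C2 releases 11 and the catalyst. The closest known reaction type is the gold- or platinum-catalysed heterocyclisation with 1,2-migration of 2-hydroxy-2-alkynyl carbonyl compounds to 3(2H)-furanones, which includes acyclic cases with methyl migration. Ring A is the one ring closed, in the 5-endo-dig mode; attack at C2 would give a four-membered ring and is excluded. The one new stereocentre, C10, is controlled by the C1 carbinol: the methyl group stays on its face of the new ring, so (R)-C1 becomes (R)-C10 (the descriptor is kept because the priority order oxygen, carbonyl carbon, chain carbon, methyl is the same at both centres). This chirality transfer follows from the concerted shift but rests on analogy. The step needs three selectivities. The carbonyl oxygen and not the O6 ether must add to C3; the bulky, weakly basic silyl ether and the placement of the carbonyl three atoms from C3 should ensure this. Only methyl can migrate, because the other two carbon substituents of C1 are ring bonds. The Z C4=C5 alkene must not isomerise, and it is a spectator as long as the reaction is short at 23 °C.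

**Step 8**
Reactants: 11 (2R)-5-{(2Z)-4-[(tert-butyldiphenylsilyl)oxy]but-2-en-2-yl}-2-{2-[(4-methoxybenzyl)oxy]ethyl}-2-methylfuran-3(2H)-one
Product: 12 (2R)-5-[(2Z)-4-hydroxybut-2-en-2-yl]-2-{2-[(4-methoxybenzyl)oxy]ethyl}-2-methylfuran-3(2H)-one
Conditions: Bu4NF, AcOH (1:1), THF, 0 → 23 °C
Reagents that add atoms: none
Why: Fluoride-mediated desilylation buffered with acetic acid; the PMB ether and the furanone, which has no base-labile β-leaving group at this stage, are inert.

**Step 9**
Reactants: 12 (2R)-5-[(2Z)-4-hydroxybut-2-en-2-yl]-2-{2-[(4-methoxybenzyl)oxy]ethyl}-2-methylfuran-3(2H)-one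
Product: 13 (2Z)-3-[(5R)-5-{2-[(4-methoxybenzyl)oxy]ethyl}-5-methyl-4-oxo-4,5-dihydrofuran-2-yl]but-2-enal
Conditions: MnO2 (activated, excess), CH2Cl2, 23 °C; filtered and used at once
Reagents that add atoms: none
Why: Allylic alcohol oxidation with MnO2, a neutral heterogeneous oxidant that should leave the Z geometry and the PMB ether intact. The enal is not stored because Z enals isomerise.

**Step 10**
Reactants: 13 (2Z)-3-[(5R)-5-{2-[(4-methoxybenzyl)oxy]ethyl}-5-methyl-4-oxo-4,5-dihydrofuran-2-yl]but-2-enal; 14 methyl propiolate
Product: 15 methyl (4S,5Z)-4-hydroxy-6-[(5R)-5-{2-[(4-methoxybenzyl)oxy]ethyl}-5-methyl-4-oxo-4,5-dihydrofuran-2-yl]hept-5-en-2-ynoate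
Conditions: Me2Zn (3 equiv), 2,6-bis{[2-(hydroxydiphenylmethyl)pyrrolidin-1-yl]methyl}-4-methylphenol (ProPhenol, antipode giving 4S, 20 mol%), Ph3PO (40 mol%), toluene, 4 °C
Reagents that add atoms: none
Why: Catalytic enantioselective alkynylation of an aldehyde with a zinc acetylide on a dinuclear zinc–ProPhenol catalyst, a reaction type that favours α,β-unsaturated aldehydes and leaves ketones alone. The catalyst selects the aldehyde face and sets C6 (4S here, 6S in the target); the sense is by analogy.

**Step 11**
Reactants: 15 methyl (4S,5Z)-4-hydroxy-6-[(5R)-5-{2-[(4-methoxybenzyl)oxy]ethyl}-5-methyl-4-oxo-4,5-dihydrofuran-2-yl]hept-5-en-2-ynoate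
Product: 17 (5R)-5-{(1Z)-2-[(5R)-5-{2-[(4-methoxybenzyl)oxy]ethyl}-5-methyl-4-oxo-4,5-dihydrofuran-2-yl]prop-1-en-1-yl}furan-2(5H)-one, via cis hydroxy enoate 16 (not isolated)
Conditions: H2 (1 atm), Pd/CaCO3 poisoned with Pb(OAc)2, quinoline, EtOAc, 23 °C; then silica gel, CH2Cl2
Reagents that add atoms: none
Why: Lindlar semi-hydrogenation gives the cis enoate, whose hydroxyl sits next to the ester and lactonises with loss of methanol. The poisoned catalyst should not reduce the conjugated trisubstituted alkenes. C6 is untouched; its descriptor becomes R only because the priorities change.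

**Step 12**
Reactants: 17 (5R)-5-{(1Z)-2-[(5R)-5-{2-[(4-methoxybenzyl)oxy]ethyl}-5-methyl-4-oxo-4,5-dihydrofuran-2-yl]prop-1-en-1-yl}furan-2(5H)-one
Product: 18 (5S)-3-(hydroxymethyl)-5-{(1Z)-2-[(5R)-5-{2-[(4-methoxybenzyl)oxy]ethyl}-5-methyl-4-oxo-4,5-dihydrofuran-2-yl]prop-1-en-1-yl}furan-2(5H)-one
Conditions: HCHO (37% aq.), imidazole (1 equiv), THF/H2O, 23 °C
Reagents that add atoms: formaldehyde, C=O
Why: Morita–Baylis–Hillman α-hydroxymethylation: imidazole adds to C7, the enolate attacks formaldehyde through C11, and loss of imidazole restores the butenolide. Formaldehyde is reactive enough that the weak base should not have time to remove C6–H, and the fully substituted furanone β-carbon C3 does not compete.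

**Step 13**
Reactants: 18 (5S)-3-(hydroxymethyl)-5-{(1Z)-2-[(5R)-5-{2-[(4-methoxybenzyl)oxy]ethyl}-5-methyl-4-oxo-4,5-dihydrofuran-2-yl]prop-1-en-1-yl}furan-2(5H)-one
Product: 19 (5S)-3-(bromomethyl)-5-{(1Z)-2-[(5R)-5-{2-[(4-methoxybenzyl)oxy]ethyl}-5-methyl-4-oxo-4,5-dihydrofuran-2-yl]prop-1-en-1-yl}furan-2(5H)-one
Conditions: CBr4, PPh3 (1.05 equiv, added last), CH2Cl2, −20 → 0 °C
Reagents that add atoms: tetrabromomethane, BrC(Br)(Br)Br
Why: Appel bromination of the primary allylic alcohol under neutral conditions, by displacement on the oxyphosphonium ion. An allylic isomer formed by SN2′ would be an equally good allyl donor.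

**Step 14**
Reactants: 19 (5S)-3-(bromomethyl)-5-{(1Z)-2-[(5R)-5-{2-[(4-methoxybenzyl)oxy]ethyl}-5-methyl-4-oxo-4,5-dihydrofuran-2-yl]prop-1-en-1-yl}furan-2(5H)-one
Product: 20 (5S)-3-(bromomethyl)-5-{(1Z)-2-[(5R)-5-(2-hydroxyethyl)-5-methyl-4-oxo-4,5-dihydrofuran-2-yl]prop-1-en-1-yl}furan-2(5H)-one
Conditions: DDQ, CH2Cl2/pH 7 buffer, 0 °C
Reagents that add atoms: none
Why: Oxidative cleavage of the PMB ether (electron transfer from the electron-rich arene, then hydrolysis of the benzylic oxocarbenium ion). The electron-poor dienone, the butenolide and the bromide should be inert, and the medium is neutral.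

**Step 15**
Reactants: 20 (5S)-3-(bromomethyl)-5-{(1Z)-2-[(5R)-5-(2-hydroxyethyl)-5-methyl-4-oxo-4,5-dihydrofuran-2-yl]prop-1-en-1-yl}furan-2(5H)-one
Product: 21 (5S)-3-(bromomethyl)-5-{(1Z)-2-[(5R)-5-methyl-4-oxo-5-(2-oxoethyl)-4,5-dihydrofuran-2-yl]prop-1-en-1-yl}furan-2(5H)-one
Conditions: Dess–Martin periodinane, CH2Cl2, 0 → 23 °C; crude aldehyde used at once
Reagents that add atoms: none
Why: Dess–Martin oxidation of the primary alcohol without base. This matters because the aldehyde has the furanone oxygen on its β-carbon and would lose it by E1cB under basic conditions.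

**Step 16**
Reactants: 21 (5S)-3-(bromomethyl)-5-{(1Z)-2-[(5R)-5-methyl-4-oxo-5-(2-oxoethyl)-4,5-dihydrofuran-2-yl]prop-1-en-1-yl}furan-2(5H)-one
Product: 22 (4Z,6S,7S,8R,10R)-8-hydroxy-1-oxo-3,10-epoxygermacra-2,4,11(13)-trien-12,6-olide
Conditions: CrCl2 (6 equiv), THF, 23 °C, slow addition of 21 to 2 mM; aq. NH4Cl
Reagents that add atoms: none
Why: Intramolecular Nozaki–Hiyama allylation (chromium Barbier): CrCl2 turns the allylic bromide into an allylchromium of trivalent chromium, which adds through C7 to the C8 aldehyde in a closed six-membered chair and regenerates C11=C13, closing ring B. C7 is set by the neighbouring C6 centre (the bond forms on the butenolide face anti to the C5 substituent, giving the trans-lactone). C8 is set by the chair, in which the ring-locked allyl unit places C9 equatorial and O8 anti to C6 (8R). The medium is neutral, so the β-alkoxy aldehyde and the lactone should survive.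

**Step 17**
Reactants: 23 tert-butyl acrylate; 24 acetaldehyde
Product: 25 tert-butyl 3-hydroxy-2-methylidenebutanoate (racemic)
Conditions: DABCO (0.5 equiv), 1,4-dioxane/H2O, 23 °C
Reagents that add atoms: none
Why: Morita–Baylis–Hillman reaction of an acrylate with an aldehyde. The carbinol centre is racemic and is removed in the next step.

**Step 18**
Reactants: 25 tert-butyl 3-hydroxy-2-methylidenebutanoate (racemic)
Product: 27 tert-butyl (2E)-2-(acetoxymethyl)but-2-enoate, via allylic acetate 26 (not isolated)
Conditions: Ac2O, DMAP (5 mol%), DABCO (1.5 equiv), THF, 0 → 65 °C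
Reagents that add atoms: acetic anhydride, CC(=O)OC(C)=O
Why: O-Acetylation, then amine-mediated SN2′–SN2′ transposition of the allylic acetate to the thermodynamically preferred primary acetate. This should end at the E trisubstituted alkene (methyl trans to the ester carbonyl), and the stereocentre of 25 disappears.

**Step 19**
Reactants: 27 tert-butyl (2E)-2-(acetoxymethyl)but-2-enoate
Product: 28 (2E)-2-(acetoxymethyl)but-2-enoic acid
Conditions: CF3CO2H/CH2Cl2 (1:4), 0 → 23 °C
Reagents that add atoms: none
Why: Acidolysis of the tert-butyl ester with loss of isobutene; the acetate and the alkene geometry are not affected.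

**Step 20**
Reactants: 22 (4Z,6S,7S,8R,10R)-8-hydroxy-1-oxo-3,10-epoxygermacra-2,4,11(13)-trien-12,6-olide; 28 (2E)-2-(acetoxymethyl)but-2-enoic acid
Product: 29 (4Z,6S,7S,8R,10R)-1-oxo-3,10-epoxygermacra-2,4,11(13)-trien-12,6-olid-8-yl (2E)-2-(acetoxymethyl)but-2-enoate (CNP0176571.1)
Conditions: 28, 2,4,6-trichlorobenzoyl chloride, Et3N, toluene, 23 °C; then 22, DMAP, 23 °C
Reagents that add atoms: none
Why: Yamaguchi esterification through the mixed anhydride and the acylpyridinium ion; acyl transfer to oxygen retains the C8 configuration. The E side chain is the thermodynamic isomer, so reversible amine addition to it should do no harm.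

---

## Compound list

1 | (2Z)-3-methylpent-2-en-4-yn-1-ol | C#C/C(C)=C\CO | starting material
2 | tert-butyl{[(2Z)-3-methylpent-2-en-4-yn-1-yl]oxy}diphenylsilane | C#C/C(C)=C\CO[Si](c1ccccc1)(c2ccccc2)C(C)(C)C | intermediate
3 | ethyl pyruvate | CCOC(=O)C(C)=O | starting material
4 | ethyl (2R,5Z)-7-[(tert-butyldiphenylsilyl)oxy]-2-hydroxy-2,5-dimethylhept-5-en-3-ynoate | CC(C)(C)[Si](c1ccccc1)(c2ccccc2)OC/C=C(/C)C#C[C@@](C)(O)C(=O)OCC | intermediate
5 | (2R,5Z)-7-[(tert-butyldiphenylsilyl)oxy]-2-hydroxy-N-methoxy-N,2,5-trimethylhept-5-en-3-ynamide | CC(C)(C)[Si](c1ccccc1)(c2ccccc2)OC/C=C(/C)C#C[C@@](C)(O)C(=O)N(C)OC | intermediate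
6 | (3R,6Z)-8-[(tert-butyldiphenylsilyl)oxy]-3-hydroxy-3,6-dimethyloct-6-en-4-yn-2-one | CC(C)(C)[Si](c1ccccc1)(c2ccccc2)OC/C=C(/C)C#C[C@@](C)(O)C(C)=O | intermediate
7 | 4-methoxybenzyl alcohol | COc1ccc(CO)cc1 | starting material
8 | 1-methoxy-4-{[(methylsulfanyl)methoxy]methyl}benzene | COc1ccc(COCSC)cc1 | intermediate
9 | 1-[(chloromethoxy)methyl]-4-methoxybenzene | COc1ccc(COCCl)cc1 | intermediate
10 | (4R,7Z)-9-[(tert-butyldiphenylsilyl)oxy]-4-hydroxy-1-[(4-methoxybenzyl)oxy]-4,7-dimethylnon-7-en-5-yn-3-one | CC(C)(C)[Si](c1ccccc1)(c2ccccc2)OC/C=C(/C)C#C[C@@](C)(O)C(=O)CCOCc3ccc(OC)cc3 | intermediate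
11 | (2R)-5-{(2Z)-4-[(tert-butyldiphenylsilyl)oxy]but-2-en-2-yl}-2-{2-[(4-methoxybenzyl)oxy]ethyl}-2-methylfuran-3(2H)-one | CC(C)(C)[Si](c1ccccc1)(c2ccccc2)OC/C=C(/C)C3=CC(=O)[C@@](C)(CCOCc4ccc(OC)cc4)O3 | intermediate
12 | (2R)-5-[(2Z)-4-hydroxybut-2-en-2-yl]-2-{2-[(4-methoxybenzyl)oxy]ethyl}-2-methylfuran-3(2H)-one | OC/C=C(/C)C1=CC(=O)[C@@](C)(CCOCc2ccc(OC)cc2)O1 | intermediate
13 | (2Z)-3-[(5R)-5-{2-[(4-methoxybenzyl)oxy]ethyl}-5-methyl-4-oxo-4,5-dihydrofuran-2-yl]but-2-enal | O=C/C=C(/C)C1=CC(=O)[C@@](C)(CCOCc2ccc(OC)cc2)O1 | intermediate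
14 | methyl propiolate | C#CC(=O)OC | starting material
15 | methyl (4S,5Z)-4-hydroxy-6-[(5R)-5-{2-[(4-methoxybenzyl)oxy]ethyl}-5-methyl-4-oxo-4,5-dihydrofuran-2-yl]hept-5-en-2-ynoate | COC(=O)C#C[C@@H](O)/C=C(/C)C1=CC(=O)[C@@](C)(CCOCc2ccc(OC)cc2)O1 | intermediate
16 | methyl (2Z,4R,5Z)-4-hydroxy-6-[(5R)-5-{2-[(4-methoxybenzyl)oxy]ethyl}-5-methyl-4-oxo-4,5-dihydrofuran-2-yl]hepta-2,5-dienoate | COC(=O)/C=C\[C@@H](O)/C=C(/C)C1=CC(=O)[C@@](C)(CCOCc2ccc(OC)cc2)O1 | intermediate
17 | (5R)-5-{(1Z)-2-[(5R)-5-{2-[(4-methoxybenzyl)oxy]ethyl}-5-methyl-4-oxo-4,5-dihydrofuran-2-yl]prop-1-en-1-yl}furan-2(5H)-one | O=C1C=C[C@@H](O1)/C=C(/C)C2=CC(=O)[C@@](C)(CCOCc3ccc(OC)cc3)O2 | intermediate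
18 | (5S)-3-(hydroxymethyl)-5-{(1Z)-2-[(5R)-5-{2-[(4-methoxybenzyl)oxy]ethyl}-5-methyl-4-oxo-4,5-dihydrofuran-2-yl]prop-1-en-1-yl}furan-2(5H)-one | O=C1C(CO)=C[C@@H](O1)/C=C(/C)C2=CC(=O)[C@@](C)(CCOCc3ccc(OC)cc3)O2 | intermediate
19 | (5S)-3-(bromomethyl)-5-{(1Z)-2-[(5R)-5-{2-[(4-methoxybenzyl)oxy]ethyl}-5-methyl-4-oxo-4,5-dihydrofuran-2-yl]prop-1-en-1-yl}furan-2(5H)-one | O=C1C(CBr)=C[C@@H](O1)/C=C(/C)C2=CC(=O)[C@@](C)(CCOCc3ccc(OC)cc3)O2 | intermediate
20 | (5S)-3-(bromomethyl)-5-{(1Z)-2-[(5R)-5-(2-hydroxyethyl)-5-methyl-4-oxo-4,5-dihydrofuran-2-yl]prop-1-en-1-yl}furan-2(5H)-one | O=C1C(CBr)=C[C@@H](O1)/C=C(/C)C2=CC(=O)[C@@](C)(CCO)O2 | intermediate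
21 | (5S)-3-(bromomethyl)-5-{(1Z)-2-[(5R)-5-methyl-4-oxo-5-(2-oxoethyl)-4,5-dihydrofuran-2-yl]prop-1-en-1-yl}furan-2(5H)-one | O=C1C(CBr)=C[C@@H](O1)/C=C(/C)C2=CC(=O)[C@@](C)(CC=O)O2 | intermediate
22 | (4Z,6S,7S,8R,10R)-8-hydroxy-1-oxo-3,10-epoxygermacra-2,4,11(13)-trien-12,6-olide | C=C1C(=O)O[C@H]2/C=C(/C)C3=CC(=O)[C@@](C)(C[C@@H](O)[C@H]12)O3 | intermediate
23 | tert-butyl acrylate | C=CC(=O)OC(C)(C)C | starting material
24 | acetaldehyde | CC=O | starting material
25 | tert-butyl 3-hydroxy-2-methylidenebutanoate (racemic) | CC(O)C(=C)C(=O)OC(C)(C)C | intermediate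
26 | tert-butyl 3-acetoxy-2-methylidenebutanoate (racemic) | CC(OC(C)=O)C(=C)C(=O)OC(C)(C)C | intermediate
27 | tert-butyl (2E)-2-(acetoxymethyl)but-2-enoate | CC(=O)OC/C(=C\C)C(=O)OC(C)(C)C | intermediate
28 | (2E)-2-(acetoxymethyl)but-2-enoic acid | CC(=O)OC/C(=C\C)C(=O)O | intermediate
29 | (4Z,6S,7S,8R,10R)-1-oxo-3,10-epoxygermacra-2,4,11(13)-trien-12,6-olid-8-yl (2E)-2-(acetoxymethyl)but-2-enoate | C=C1C(=O)O[C@H]2/C=C(/C)C3=CC(=O)[C@@](C)(C[C@@H](OC(=O)/C(=C/C)COC(C)=O)[C@H]12)O3 | target

## Step count and least certain steps

Total step count: 20 (15 on the main line, 2 for 9, 3 for 28). Longest linear sequence: 15 steps, from 1 to 29 (steps 1, 2, 3, 6–16 and 20).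

**Step 7 (key step).** The most likely failure is loss of stereochemical fidelity or of alkene geometry. If the oxocarbenium ion reopens, or if the gold-bound enyne develops allyl-cation character over C3–C5 before the oxygen attacks, the shift no longer reports the C1 configuration and the C4=C5 bond can rotate. Attack of the O6 ether on C3 is a second possible diversion. The fallback does not use the shift and takes C10 from the chiral pool. It sets out from 2 and commercial (R)-citramalic acid. The acid is converted with 2,2-dimethoxypropane and an acid catalyst into the dioxolanone acid F1. The free carboxyl group is reduced with BH3·THF to the primary alcohol F2, which is etherified with 4-methoxybenzyl trichloroacetimidate under acid catalysis to the PMB ether F3. Aminolysis with MeNH(OMe)·HCl and i-PrMgCl opens the dioxolanone to the Weinreb amide F4. The lithium acetylide of 2 (n-BuLi, THF, −78 °C, two equivalents) adds to give the hydroxy ynone F5. Conjugate addition of the tertiary hydroxyl to the ynone, promoted by Et2NH in EtOH, then closes ring A and comes back to the route at 11.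

**Step 16.** The most likely failure is poor facial selectivity at the aldehyde. The rigid Z diene and butenolide hold C7 and C9 close, so closure itself is plausible, but the tether could force C9 axial in the chair and give the C8 epimer. The fallback sets out from 21: if the cyclisation delivers the 8S alcohol F6, a Mitsunobu esterification with 28 (PPh3, diisopropyl azodicarboxylate, toluene) inverts C8 while installing the side chain and comes back to the route at 29.

**Step 10.** The most likely failure is Z to E isomerisation of the enal during the slow, Lewis-acidic zinc reaction, with erosion of facial selectivity as a consequence. The fallback sets out from 13. Lithiated methyl propiolate is added at −78 °C, fast enough to outrun isomerisation, which gives 15 mixed with the 4R epimer F7. The mixture is oxidised (Dess–Martin periodinane) to the ynone F8, and a Corey–Bakshi–Shibata reduction (2-methyl-CBS-oxazaborolidine, antipode giving 4S, catecholborane, −78 °C), with the alkyne as the small group, comes back to the route at 15.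

**Step 12.** The most likely failure is racemisation at C6. C6–H is γ to the butenolide carbonyl and allylic to the dienone, so deprotonation to a furanolate by the amine catalyst can compete with hydroxymethylation. The fallback is neutral and sets out from 15. Hydrostannation (Bu3SnH, Pd(PPh3)4, THF) places tin on C11 syn to the new C7–H, and lactonisation gives the α-stannyl butenolide F9. Iododestannylation (I2, CH2Cl2, 0 °C) gives the α-iodo butenolide F10. Stille coupling with (tributylstannyl)methanol (Pd(PPh3)4, dioxane, 80 °C) comes back to the route at 18.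

**Step 2.** The most likely failures are self-aldol condensation of the enolisable keto ester under the warm amine/zinc conditions and modest enantioselectivity with so small a ketone substituent. The fallback forms the other carbon–carbon bond of the carbinol and sets out from 2. Lithiation (n-BuLi, −78 °C) and acylation with diethyl oxalate give the alkynyl keto ester F11, which cannot enolise. Catalytic enantioselective addition of Me2Zn to its ketone (Ti(Oi-Pr)4 with a chiral salen-type ligand, antipode giving 2R) comes back to the route at 4.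

## Further compounds

F1 | step 7 | [(4R)-2,2,4-trimethyl-5-oxo-1,3-dioxolan-4-yl]acetic acid | CC1(C)OC(=O)[C@@](C)(CC(=O)O)O1
F2 | step 7 | (5R)-5-(2-hydroxyethyl)-2,2,5-trimethyl-1,3-dioxolan-4-one | CC1(C)OC(=O)[C@@](C)(CCO)O1
F3 | step 7 | (5R)-5-{2-[(4-methoxybenzyl)oxy]ethyl}-2,2,5-trimethyl-1,3-dioxolan-4-one | CC1(C)OC(=O)[C@@](C)(CCOCc2ccc(OC)cc2)O1
F4 | step 7 | (2R)-2-hydroxy-N-methoxy-4-[(4-methoxybenzyl)oxy]-N,2-dimethylbutanamide | CON(C)C(=O)[C@@](C)(CCOCc1ccc(OC)cc1)O
F5 | step 7 | (3R,7Z)-9-[(tert-butyldiphenylsilyl)oxy]-3-hydroxy-1-[(4-methoxybenzyl)oxy]-3,7-dimethylnon-7-en-5-yn-4-one | CC(C)(C)[Si](c1ccccc1)(c2ccccc2)OC/C=C(/C)C#CC(=O)[C@@](C)(CCOCc3ccc(OC)cc3)O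
F6 | step 16 | (4Z,6S,7S,8S,10R)-8-hydroxy-1-oxo-3,10-epoxygermacra-2,4,11(13)-trien-12,6-olide | C=C1C(=O)O[C@H]2/C=C(/C)C3=CC(=O)[C@@](C)(C[C@H](O)[C@H]12)O3
F7 | step 10 | methyl (4R,5Z)-4-hydroxy-6-[(5R)-5-{2-[(4-methoxybenzyl)oxy]ethyl}-5-methyl-4-oxo-4,5-dihydrofuran-2-yl]hept-5-en-2-ynoate | COC(=O)C#C[C@H](O)/C=C(/C)C1=CC(=O)[C@@](C)(CCOCc2ccc(OC)cc2)O1
F8 | step 10 | methyl (5Z)-6-[(5R)-5-{2-[(4-methoxybenzyl)oxy]ethyl}-5-methyl-4-oxo-4,5-dihydrofuran-2-yl]-4-oxohept-5-en-2-ynoate | COC(=O)C#CC(=O)/C=C(/C)C1=CC(=O)[C@@](C)(CCOCc2ccc(OC)cc2)O1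
F9 | step 12 | (5S)-5-{(1Z)-2-[(5R)-5-{2-[(4-methoxybenzyl)oxy]ethyl}-5-methyl-4-oxo-4,5-dihydrofuran-2-yl]prop-1-en-1-yl}-3-(tributylstannyl)furan-2(5H)-one | O=C1C([Sn](CCCC)(CCCC)CCCC)=C[C@@H](O1)/C=C(/C)C2=CC(=O)[C@@](C)(CCOCc3ccc(OC)cc3)O2
F10 | step 12 | (5S)-3-iodo-5-{(1Z)-2-[(5R)-5-{2-[(4-methoxybenzyl)oxy]ethyl}-5-methyl-4-oxo-4,5-dihydrofuran-2-yl]prop-1-en-1-yl}furan-2(5H)-one | O=C1C(I)=C[C@@H](O1)/C=C(/C)C2=CC(=O)[C@@](C)(CCOCc3ccc(OC)cc3)O2
F11 | step 2 | ethyl (5Z)-7-[(tert-butyldiphenylsilyl)oxy]-5-methyl-2-oxohept-5-en-3-ynoate | CC(C)(C)[Si](c1ccccc1)(c2ccccc2)OC/C=C(/C)C#CC(=O)C(=O)OCC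
A1 | alternative 1 | eleven-membered cyclic sulfone with SO2 between C4 and C5, C8 silyl ether, lactone without C13 (C4 either epimer) | C1C(=O)O[C@H]2CS(=O)(=O)C(C)C3=CC(=O)[C@@](C)(C[C@@H](O[Si](C)(C)C(C)(C)C)[C@H]12)O3
A2 | alternative 1 | C8-silylated tricyclic core lacking the exocyclic methylene | C1C(=O)O[C@H]2/C=C(/C)C3=CC(=O)[C@@](C)(C[C@@H](O[Si](C)(C)C(C)(C)C)[C@H]12)O3
A3 | alternative 2 | open-chain C1 aldehyde with terminal Z enyne, C6 triethylsilyl ether, C8 tert-butyldimethylsilyl ether, C10 methoxymethyl ether | C#C/C(C)=C\[C@H](O[Si](CC)(CC)CC)[C@@H](C(=C)COCc1ccc(OC)cc1)[C@H](O[Si](C)(C)C(C)(C)C)C[C@@](C)(OCOC)C=O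
A4 | alternative 2 | ten-membered Z enynol (C1 carbinol, either epimer) | OC1C#C/C(C)=C\[C@H](O[Si](CC)(CC)CC)[C@@H](C(=C)COCc2ccc(OC)cc2)[C@H](O[Si](C)(C)C(C)(C)C)C[C@@]1(C)OCOC
A5 | alternative 3 | furanone with Z alkenyl iodide at C5, C6 aldehyde on C7, C12 methyl ester, C8 silyl ether | I/C=C(/C)C1=CC(=O)[C@@](C)(C[C@@H](O[Si](C)(C)C(C)(C)C)[C@@H](C=O)C(=C)C(=O)OC)O1
A6 | alternative 3 | C8-silylated tricyclic core with the methylene lactone | C=C1C(=O)O[C@H]2/C=C(/C)C3=CC(=O)[C@@](C)(C[C@@H](O[Si](C)(C)C(C)(C)C)[C@H]12)O3
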